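**Retrosynthetic overview**
1. C11=C12 is made last by HWE olefination of the bicyclic C15 hydroxy‑enal 22 with the C10 tetraenyl phosphonate 34; 34 comes from a Suzuki coupling of two pieces (28, 33) made from one iodo‑alcohol (26).
2. The dihydrofuran (second and last ring; O–C8 bond and the C8 centre) comes from Ag(I) 5‑endo cycloisomerisation of the α‑hydroxy vinylallene 19, with axis‑to‑centre chirality transfer.
3. The key C8–C9 bond and the allene axis come from a Rh(I)‑catalysed syn‑SN2′ alkenylation of the terminal alkynyl epoxide 15 with alkenylboronate 18 (new reaction).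
4. Epoxy‑alkyne 15 comes from 3‑silyloxy‑β‑cyclogeraniol 11 by Sharpless epoxidation (sets C5/C6), oxidation and Colvin homologation; C3 is set by IpcBH2 hydroboration of a safranol ether.
5. The carbocycle is formed first (mesityl oxide + methyl acetoacetate annulation); ring order: cyclohexene → temporary epoxide → dihydrofuran.

Assumption: every carbon source that ends up in the target is numbered as a starting material (each ≤ 8 non‑H atoms); silyl, MOP, boron, phosphorus and tin carriers are treated as reagents or protecting groups; locants C1–C20/C12′ in the explanations follow carotenoid numbering (the ring carbinol is R in 9–11 and S from 12 on only because CIP priorities change).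

Nothing here has been run; two stereochemical assignments rest on models rather than on direct precedent I can confirm: the sense of IpcBH2 in step 6 and the syn course of the new step 14.

**Route**

Step 1
Reactants: 1 mesityl oxide; 2 methyl acetoacetate
Product: 3 methyl 2,6,6-trimethyl-4-oxocyclohex-2-ene-1-carboxylate (racemic)
Conditions: BF3·OEt2 (cat.), neat, 0 → 25 °C, 3 d; distil
Reagents that add atoms: none
Why: Lewis‑acid‑promoted Michael addition of the acetoacetate to mesityl oxide followed by intramolecular aldol condensation (Robinson‑type annulation) assembles C1–C7 and all three ring methyls; the C6 centre is erased in step 3.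

Step 2
Reactants: 3 methyl 2,6,6-trimethyl-4-oxocyclohex-2-ene-1-carboxylate
Product: 4 methyl 4-hydroxy-2,6,6-trimethylcyclohex-2-ene-1-carboxylate (diastereomer mixture, racemic)
Conditions: NaBH4, CeCl3·7H2O, MeOH, 0 °C
Reagents that add atoms: none
Why: Luche reduction gives clean 1,2‑reduction of the enone and leaves the ester; stereochemistry is irrelevant here.

Step 3
Reactants: 4 methyl 4-hydroxy-2,6,6-trimethylcyclohex-2-ene-1-carboxylate
Product: 5 methyl 2,6,6-trimethylcyclohexa-1,3-diene-1-carboxylate (methyl safranate)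
Conditions: p‑TsOH·H2O (5 mol %), toluene, reflux, Dean–Stark
Reagents that add atoms: none
Why: Acid‑catalysed 1,4‑dehydration through the allylic cation ends in loss of the acidic H6, giving the ester‑conjugated 1,3‑diene (achiral).

Step 4
Reactants: 5 methyl safranate
Product: 6 (2,6,6-trimethylcyclohexa-1,3-dien-1-yl)methanol (safranol)
Conditions: LiAlH4, Et2O, 0 °C
Reagents that add atoms: none
Why: Hydride 1,2‑reduction of the hindered dienoate to the primary allylic alcohol.

Step 5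
Reactants: 6 safranol
Product: 7 1-{[(2-methoxypropan-2-yl)oxy]methyl}-2,6,6-trimethylcyclohexa-1,3-diene
Conditions: 2‑methoxypropene, PPTS (2 mol %), CH2Cl2, 0 °C
Reagents that add atoms: 2‑methoxypropene, COC(C)=C
Why: Acid‑catalysed acetalisation masks the OH as a MOP ether so that the borane in step 6 sees only the diene.

Step 6
Reactants: 7 safranol MOP ether
Product: 9 (1R)-4-{[(2-methoxypropan-2-yl)oxy]methyl}-3,5,5-trimethylcyclohex-3-en-1-ol, via alkyl(isopinocampheyl)borane 8 (not isolated)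
Conditions: IpcBH2 [from (+)‑α‑pinene], THF, −25 °C, 24 h; then 3 M NaOH, 30 % H2O2, 0 → 25 °C
Reagents that add atoms: isopinocampheylborane, C[C@H]1[C@H](B)C[C@@H]2C[C@H]1C2(C)C (B and Ipc, in 8 only); hydrogen peroxide, OO
Why: Brown asymmetric hydroboration: the bulky monoalkylborane adds only to the disubstituted C3=C4 bond with boron at the less hindered diene terminus C3, and oxidation with retention sets the C3 carbinol (R here, by the Brown model for IpcBH2 from (+)‑α‑pinene); any enantiomer that leaks through becomes a separable diastereomer in step 9.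

Step 7
Reactants: 9 MOP‑protected (R)‑alcohol
Product: 10 tert-butyl{[(1R)-4-{[(2-methoxypropan-2-yl)oxy]methyl}-3,5,5-trimethylcyclohex-3-en-1-yl]oxy}dimethylsilane
Conditions: TBSCl, imidazole, DMF, 25 °C
Reagents that add atoms: tert‑butyldimethylsilyl chloride, CC(C)(C)[Si](C)(C)Cl
Why: Standard silylation of the unhindered secondary alcohol; the MOP acetal is stable to base.

Step 8
Reactants: 10 MOP/TBS diether
Product: 11 [(4R)-4-{[tert-butyl(dimethyl)silyl]oxy}-2,6,6-trimethylcyclohex-1-en-1-yl]methanol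
Conditions: PPTS (5 mol %), MeOH, 0 °C, 15 min
Reagents that add atoms: none
Why: Trans‑acetalisation to methanol removes the very labile MOP group while the secondary TBS ether survives.

Step 9
Reactants: 11 3‑silyloxy‑β‑cyclogeraniol
Product: 12 [(1R,4S,6R)-4-{[tert-butyl(dimethyl)silyl]oxy}-2,2,6-trimethyl-7-oxabicyclo[4.1.0]heptan-1-yl]methanol (epoxide O anti to OTBS)
Conditions: Ti(OiPr)4 (1.0 equiv), D‑(−)‑diethyl tartrate (1.2 equiv), t‑BuOOH (2 equiv), 4 Å MS, CH2Cl2, −20 °C
Reagents that add atoms: tert‑butyl hydroperoxide, CC(C)(C)OO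
Why: Sharpless asymmetric epoxidation: the D‑(−)‑tartrate complex delivers oxygen to the face of the tetrasubstituted allylic alcohol anti to the C3 silyloxy group (reagent control), setting C5 (R, final) and the temporary C6 centre.

Step 10
Reactants: 12 epoxy alcohol
Product: 13 (1S,4S,6R)-4-{[tert-butyl(dimethyl)silyl]oxy}-2,2,6-trimethyl-7-oxabicyclo[4.1.0]heptane-1-carbaldehyde
Conditions: TPAP (5 mol %), NMO (1.5 equiv), 4 Å MS, CH2Cl2, 25 °C
Reagents that add atoms: none
Why: Ley–Griffith oxidation of the hindered primary alcohol; the aldehyde has no α‑H, so nothing can epimerise.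

Step 11
Reactants: 13 epoxy aldehyde; 14 (trimethylsilyl)diazomethane
Product: 15 tert-butyl{[(1R,4S,6R)-1-ethynyl-2,2,6-trimethyl-7-oxabicyclo[4.1.0]heptan-4-yl]oxy}dimethylsilane
Conditions: 14, n‑BuLi, THF, −78 °C; add 13; −78 → 25 °C
Reagents that add atoms: none
Why: Colvin homologation (Shioiri protocol): addition of LiC(N2)SiMe3, Peterson elimination, N2 loss and 1,2‑H shift of the alkylidene carbene give the terminal alkyne (C8) without touching the epoxide.

Step 12
Reactants: 16 but-2-yn-1-ol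
Product: 17 (but-2-yn-1-yloxy)(tert-butyl)dimethylsilane
Conditions: TBSCl, imidazole, CH2Cl2, 25 °C
Reagents that add atoms: tert‑butyldimethylsilyl chloride, CC(C)(C)[Si](C)(C)Cl
Why: Routine silylation of the primary propargylic alcohol.

Step 13
Reactants: 17 butynyl TBS ether
Product: 18 tert-butyldimethyl{[(2Z)-3-(4,4,5,5-tetramethyl-1,3,2-dioxaborolan-2-yl)but-2-en-1-yl]oxy}silane
Conditions: CuCl (5 mol %), Xantphos (5 mol %), NaOt‑Bu (10 mol %), B2pin2 (1.1 equiv), MeOH (2 equiv), THF, 25 °C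
Reagents that add atoms: bis(pinacolato)diboron, CC1(C)OB(OC1(C)C)B1OC(C)(C)C(C)(C)O1
Why: Cu‑catalysed syn borylcupration/protonation (formal hydroboration) of a propargylic ether places boron distal to oxygen and, by syn addition, trans to CH2OTBS, which fixes the later 9E geometry.

Step 14
Reactants: 15 epoxy alkyne; 18 alkenylboronate
Product: 19 (1R,5S)-5-{[tert-butyl(dimethyl)silyl]oxy}-2-[(3E)-5-{[tert-butyl(dimethyl)silyl]oxy}-3-methylpenta-1,3-dien-1-ylidene]-1,3,3-trimethylcyclohexan-1-ol, (S) allene axis [(3S,5R,6S) in carotenoid numbering]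
Conditions: [Rh(OH)(cod)]2 (3 mol %), 18 (1.5 equiv), KOH (20 mol %), 1,4‑dioxane/H2O 10:1, 25 °C, 15 added over 2 h
Reagents that add atoms: none
Why: Proposed new method: Rh(I)‑catalysed syn‑SN2′ alkenylation of a terminal alkynyl epoxide — the alkenyl–Rh formed by transmetalation adds syn across C7≡C8 with Rh at C7 (held by the epoxide oxygen) and the alkenyl group at the unhindered terminal carbon, and syn β‑oxygen elimination then opens the epoxide so that the new C8–C9 bond lies on the side from which the C6–O bond departs, which fixes the allene axis from the C5/C6 centres while C5–O stays intact; the quaternary propargylic carbon and slow addition should suppress Rh‑acetylide oligomerisation; the closest known reaction type is the Rh‑catalysed syn‑selective arylation of internal alkynyl oxiranes with arylboronic acids (carborhodation/β‑oxygen elimination), not shown for alkenylboronates, terminal alkynes or this hindered epoxide.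

Step 15
Reactants: 19 α‑hydroxy vinylallene
Product: 20 tert-butyl{[(2E)-3-[(2R,6S,7aR)-6-{[tert-butyl(dimethyl)silyl]oxy}-4,4,7a-trimethyl-2,4,5,6,7,7a-hexahydro-1-benzofuran-2-yl]but-2-en-1-yl]oxy}dimethylsilane
Conditions: AgNO3 (0.2 equiv), CaCO3, acetone/H2O 9:1, 25 °C, dark
Reagents that add atoms: none
Why: Ag(I)‑catalysed 5‑endo cycloisomerisation of an α‑hydroxyallene (Marshall/Krause type): the tertiary OH attacks C8 in the plane of the C7=C8 π‑bond anti to silver, so the allene axis is transferred to the C8 centre (R, side chain trans to the C5 methyl), and protodemetalation closes the dihydrofuran.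

Step 16
Reactants: 20 bis‑silyl ether
Product: 21 (2R,6S,7aR)-2-[(2E)-4-hydroxybut-2-en-2-yl]-4,4,7a-trimethyl-2,4,5,6,7,7a-hexahydro-1-benzofuran-6-ol
Conditions: TBAF (2.5 equiv), THF, 0 → 25 °C
Reagents that add atoms: none
Why: Fluoride desilylation under basic conditions avoids acid, which would ionise the doubly allylic C8–O bond and epimerise C8.

Step 17
Reactants: 21 diol
Product: 22 (2E)-3-[(2R,6S,7aR)-6-hydroxy-4,4,7a-trimethyl-2,4,5,6,7,7a-hexahydro-1-benzofuran-2-yl]but-2-enal
Conditions: activated MnO2 (20 equiv), CH2Cl2, 25 °C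
Reagents that add atoms: none
Why: MnO2 oxidises only the allylic primary alcohol and leaves the saturated secondary C3–OH and the alkene geometry untouched.

Step 18
Reactants: 23 prop-2-yn-1-ol; 24 trimethylaluminium
Product: 26 (2E)-3-iodo-2-methylprop-2-en-1-ol, via alkenylalane 25 (not isolated)
Conditions: 24 (3 equiv), Cp2ZrCl2 (25 mol %), CH2Cl2, 0 → 25 °C; then I2, THF, −30 → 0 °C
Reagents that add atoms: iodine, II
Why: Negishi Zr‑catalysed carboalumination adds Me and Al syn across the alkyne (Me to the internal carbon), and iodinolysis with retention gives the E iodide that carries C13/C20 and C13′/C20′.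

Step 19
Reactants: 26 iodo alcohol
Product: 27 (1E)-3-bromo-1-iodo-2-methylprop-1-ene
Conditions: PBr3 (0.4 equiv), Et2O, 0 °C
Reagents that add atoms: phosphorus tribromide, BrP(Br)Br
Why: SN2 bromination of the primary allylic alcohol; the vinyl iodide geometry is not affected.

Step 20
Reactants: 27 allylic bromide
Product: 28 diethyl [(2E)-3-iodo-2-methylprop-2-en-1-yl]phosphonate
Conditions: P(OEt)3, neat, 90 °C
Reagents that add atoms: triethyl phosphite, CCOP(OCC)OCC
Why: Michaelis–Arbuzov reaction of the reactive allylic bromide.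

Step 21
Reactants: 26 iodo alcohol
Product: 29 tert-butyl{[(2E)-3-iodo-2-methylprop-2-en-1-yl]oxy}dimethylsilane
Conditions: TBSCl, imidazole, CH2Cl2, 25 °C
Reagents that add atoms: tert‑butyldimethylsilyl chloride, CC(C)(C)[Si](C)(C)Cl
Why: Routine silylation; this TBS group is carried to the last step.

Step 22
Reactants: 29 vinyl iodide; 30 ethynyltrimethylsilane
Product: 31 tert-butyldimethyl{[(2E)-2-methyl-5-(trimethylsilyl)pent-2-en-4-yn-1-yl]oxy}silane
Conditions: Pd(PPh3)2Cl2 (2 mol %), CuI (4 mol %), Et3N, THF, 25 °C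
Reagents that add atoms: none
Why: Sonogashira coupling proceeds with retention of the vinyl iodide geometry and brings in C15/C15′.

Step 23
Reactants: 31 silyl enyne
Product: 32 tert-butyl{[(2E)-2-methylpent-2-en-4-yn-1-yl]oxy}dimethylsilane
Conditions: K2CO3 (0.2 equiv), MeOH, 25 °C
Reagents that add atoms: none
Why: Methanolysis of the alkynyl C–Si bond; the silyl ether is stable.

Step 24
Reactants: 32 terminal enyne
Product: 33 tert-butyldimethyl{[(2E,4E)-2-methyl-5-(4,4,5,5-tetramethyl-1,3,2-dioxaborolan-2-yl)penta-2,4-dien-1-yl]oxy}silane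
Conditions: pinacolborane (1.2 equiv), Cp2Zr(H)Cl (10 mol %), Et3N (10 mol %), CH2Cl2, 25 °C
Reagents that add atoms: pinacolborane, [H]B1OC(C)(C)C(C)(C)O1
Why: Zr‑catalysed syn, anti‑Markovnikov hydroboration of the terminal alkyne gives the E alkenylboronate.

Step 25
Reactants: 28 iodo phosphonate; 33 dienylboronate
Product: 34 diethyl [(2E,4E,6E)-8-{[tert-butyl(dimethyl)silyl]oxy}-2,7-dimethylocta-2,4,6-trien-1-yl]phosphonate
Conditions: Pd(dppf)Cl2·CH2Cl2 (3 mol %), 3 M aq K3PO4 (3 equiv), THF, 25 °C, dark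
Reagents that add atoms: none
Why: Suzuki–Miyaura coupling forms C14–C15 with retention at both sp2 partners and tolerates the phosphonate.

Step 26
Reactants: 22 hydroxy enal; 34 tetraenyl phosphonate
Product: 35 (2R,6S,7aR)-2-[(2E,4E,6E,8E,10E)-12-{[tert-butyl(dimethyl)silyl]oxy}-6,11-dimethyldodeca-2,4,6,8,10-pentaen-2-yl]-4,4,7a-trimethyl-2,4,5,6,7,7a-hexahydro-1-benzofuran-6-ol
Conditions: 34 (1.5 equiv), NaHMDS (1.45 equiv), THF, −78 °C; add 22; −78 → 0 °C, dark
Reagents that add atoms: none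
Why: Horner–Wadsworth–Emmons olefination of an enal with an allylic phosphonate anion forms C11=C12 with E selectivity; no carbanion is generated next to C8, so the ring ether is safe.

Step 27
Reactants: 35 silyl ether
Product: 36 (2R,6S,7aR)-2-[(2E,4E,6E,8E,10E)-12-hydroxy-6,11-dimethyldodeca-2,4,6,8,10-pentaen-2-yl]-4,4,7a-trimethyl-2,4,5,6,7,7a-hexahydro-1-benzofuran-6-ol (CNP0239155.2)
Conditions: TBAF (1.5 equiv), THF, 0 → 25 °C, dark
Reagents that add atoms: none
Why: Fluoride cleavage of the primary allylic TBS ether under non‑acidic conditions preserves C8 and the all‑E pentaene.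

**Compound list**

1 | mesityl oxide (4-methylpent-3-en-2-one) | CC(=O)C=C(C)C | starting material
2 | methyl acetoacetate | CC(=O)CC(=O)OC | starting material
3 | methyl 2,6,6-trimethyl-4-oxocyclohex-2-ene-1-carboxylate (racemic) | COC(=O)C1C(C)=CC(=O)CC1(C)C | intermediate
4 | methyl 4-hydroxy-2,6,6-trimethylcyclohex-2-ene-1-carboxylate (diastereomer mixture) | COC(=O)C1C(C)=CC(O)CC1(C)C | intermediate
5 | methyl 2,6,6-trimethylcyclohexa-1,3-diene-1-carboxylate | COC(=O)C1=C(C)C=CCC1(C)C | intermediate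
6 | (2,6,6-trimethylcyclohexa-1,3-dien-1-yl)methanol | OCC1=C(C)C=CCC1(C)C | intermediate
7 | 1-{[(2-methoxypropan-2-yl)oxy]methyl}-2,6,6-trimethylcyclohexa-1,3-diene | COC(C)(C)OCC1=C(C)C=CCC1(C)C | intermediate
8 | [(1R)-4-{[(2-methoxypropan-2-yl)oxy]methyl}-3,5,5-trimethylcyclohex-3-en-1-yl](isopinocampheyl)borane | C[C@H]1[C@H](B[C@H]2CC(C)(C)C(COC(C)(C)OC)=C(C)C2)C[C@@H]3C[C@H]1C3(C)C | intermediate
9 | (1R)-4-{[(2-methoxypropan-2-yl)oxy]methyl}-3,5,5-trimethylcyclohex-3-en-1-ol | COC(C)(C)OCC1=C(C)C[C@@H](O)CC1(C)C | intermediate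
10 | tert-butyl{[(1R)-4-{[(2-methoxypropan-2-yl)oxy]methyl}-3,5,5-trimethylcyclohex-3-en-1-yl]oxy}dimethylsilane | COC(C)(C)OCC1=C(C)C[C@@H](O[Si](C)(C)C(C)(C)C)CC1(C)C | intermediate
11 | [(4R)-4-{[tert-butyl(dimethyl)silyl]oxy}-2,6,6-trimethylcyclohex-1-en-1-yl]methanol | OCC1=C(C)C[C@@H](O[Si](C)(C)C(C)(C)C)CC1(C)C | intermediate
12 | [(1R,4S,6R)-4-{[tert-butyl(dimethyl)silyl]oxy}-2,2,6-trimethyl-7-oxabicyclo[4.1.0]heptan-1-yl]methanol | OC[C@]12C(C)(C)C[C@H](O[Si](C)(C)C(C)(C)C)C[C@@]1(C)O2 | intermediate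
13 | (1S,4S,6R)-4-{[tert-butyl(dimethyl)silyl]oxy}-2,2,6-trimethyl-7-oxabicyclo[4.1.0]heptane-1-carbaldehyde | O=C[C@]12C(C)(C)C[C@H](O[Si](C)(C)C(C)(C)C)C[C@@]1(C)O2 | intermediate
14 | (trimethylsilyl)diazomethane | C[Si](C)(C)C=[N+]=[N-] | starting material
15 | tert-butyl{[(1R,4S,6R)-1-ethynyl-2,2,6-trimethyl-7-oxabicyclo[4.1.0]heptan-4-yl]oxy}dimethylsilane | C#C[C@]12C(C)(C)C[C@H](O[Si](C)(C)C(C)(C)C)C[C@@]1(C)O2 | intermediate
16 | but-2-yn-1-ol | CC#CCO | starting material
17 | (but-2-yn-1-yloxy)(tert-butyl)dimethylsilane | CC#CCO[Si](C)(C)C(C)(C)C | intermediate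
18 | tert-butyldimethyl{[(2Z)-3-(4,4,5,5-tetramethyl-1,3,2-dioxaborolan-2-yl)but-2-en-1-yl]oxy}silane | C/C(B1OC(C)(C)C(C)(C)O1)=C\CO[Si](C)(C)C(C)(C)C | intermediate
19 | (1R,5S)-5-{[tert-butyl(dimethyl)silyl]oxy}-2-[(3E)-5-{[tert-butyl(dimethyl)silyl]oxy}-3-methylpenta-1,3-dien-1-ylidene]-1,3,3-trimethylcyclohexan-1-ol, (S) allene axis | C[C@@]1(O)C[C@@H](O[Si](C)(C)C(C)(C)C)CC(C)(C)C1=[C@]=C([H])/C(C)=C/CO[Si](C)(C)C(C)(C)C | intermediate
20 | tert-butyl{[(2E)-3-[(2R,6S,7aR)-6-{[tert-butyl(dimethyl)silyl]oxy}-4,4,7a-trimethyl-2,4,5,6,7,7a-hexahydro-1-benzofuran-2-yl]but-2-en-1-yl]oxy}dimethylsilane | CC(C)(C)[Si](C)(C)OC/C=C(\C)[C@H]1C=C2C(C)(C)C[C@H](O[Si](C)(C)C(C)(C)C)C[C@@]2(C)O1 | intermediate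
21 | (2R,6S,7aR)-2-[(2E)-4-hydroxybut-2-en-2-yl]-4,4,7a-trimethyl-2,4,5,6,7,7a-hexahydro-1-benzofuran-6-ol | OC/C=C(\C)[C@H]1C=C2C(C)(C)C[C@H](O)C[C@@]2(C)O1 | intermediate
22 | (2E)-3-[(2R,6S,7aR)-6-hydroxy-4,4,7a-trimethyl-2,4,5,6,7,7a-hexahydro-1-benzofuran-2-yl]but-2-enal | O=C/C=C(\C)[C@H]1C=C2C(C)(C)C[C@H](O)C[C@@]2(C)O1 | intermediate
23 | prop-2-yn-1-ol | C#CCO | starting material
24 | trimethylaluminium | C[Al](C)C | starting material
25 | dimethyl[(1E)-3-[(dimethylalumanyl)oxy]-2-methylprop-1-en-1-yl]alumane | C[Al](C)/C=C(\C)CO[Al](C)C | intermediate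
26 | (2E)-3-iodo-2-methylprop-2-en-1-ol | OC/C(C)=C/I | intermediate
27 | (1E)-3-bromo-1-iodo-2-methylprop-1-ene | BrC/C(C)=C/I | intermediate
28 | diethyl [(2E)-3-iodo-2-methylprop-2-en-1-yl]phosphonate | CCOP(=O)(OCC)C/C(C)=C/I | intermediate
29 | tert-butyl{[(2E)-3-iodo-2-methylprop-2-en-1-yl]oxy}dimethylsilane | CC(C)(C)[Si](C)(C)OC/C(C)=C/I | intermediate
30 | ethynyltrimethylsilane | C#C[Si](C)(C)C | starting material
31 | tert-butyldimethyl{[(2E)-2-methyl-5-(trimethylsilyl)pent-2-en-4-yn-1-yl]oxy}silane | CC(C)(C)[Si](C)(C)OC/C(C)=C/C#C[Si](C)(C)C | intermediate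
32 | tert-butyl{[(2E)-2-methylpent-2-en-4-yn-1-yl]oxy}dimethylsilane | CC(C)(C)[Si](C)(C)OC/C(C)=C/C#C | intermediate
33 | tert-butyldimethyl{[(2E,4E)-2-methyl-5-(4,4,5,5-tetramethyl-1,3,2-dioxaborolan-2-yl)penta-2,4-dien-1-yl]oxy}silane | CC(C)(C)[Si](C)(C)OC/C(C)=C/C=C/B1OC(C)(C)C(C)(C)O1 | intermediate
34 | diethyl [(2E,4E,6E)-8-{[tert-butyl(dimethyl)silyl]oxy}-2,7-dimethylocta-2,4,6-trien-1-yl]phosphonate | CCOP(=O)(OCC)C/C(C)=C/C=C/C=C(\C)CO[Si](C)(C)C(C)(C)C | intermediate
35 | (2R,6S,7aR)-2-[(2E,4E,6E,8E,10E)-12-{[tert-butyl(dimethyl)silyl]oxy}-6,11-dimethyldodeca-2,4,6,8,10-pentaen-2-yl]-4,4,7a-trimethyl-2,4,5,6,7,7a-hexahydro-1-benzofuran-6-ol | CC(/C=C/C=C(\C)[C@H]1C=C2C(C)(C)C[C@H](O)C[C@@]2(C)O1)=C\C=C\C=C(/C)CO[Si](C)(C)C(C)(C)C | intermediate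
36 | (2R,6S,7aR)-2-[(2E,4E,6E,8E,10E)-12-hydroxy-6,11-dimethyldodeca-2,4,6,8,10-pentaen-2-yl]-4,4,7a-trimethyl-2,4,5,6,7,7a-hexahydro-1-benzofuran-6-ol | CC(/C=C/C=C(\C)[C@H]1C=C2C(C)(C)C[C@H](O)C[C@@]2(C)O1)=C\C=C\C=C(/C)CO | target

**Step count and risks**

Total step count: 27. Longest linear sequence: 17 (steps 1–11, 14–17, 26, 27).

Steps most likely to fail:

1. Step 14 (proposed new Rh coupling). The terminal alkyne may form Rh acetylides and oligomerise, the alkenyl–Rh may be protonated before it inserts, and the syn course is assumed by analogy. The fallback sets out from 15 and 18 and comes back at 19, using known reactions with the roles of carbon and hydrogen exchanged. Boronate 18 is iodinated with retention (I2, aq NaOH, THF) to tert-butyl{[(2E)-3-iodobut-2-en-1-yl]oxy}dimethylsilane F1. Sonogashira coupling of F1 with 15 (Pd(PPh3)4, CuI, Et3N) gives the enynyl epoxide tert-butyl{[(2E)-3-methyl-5-[(1R,4S,6R)-4-{[tert-butyl(dimethyl)silyl]oxy}-2,2,6-trimethyl-7-oxabicyclo[4.1.0]heptan-1-yl]pent-2-en-4-yn-1-yl]oxy}dimethylsilane F2. Pd(0)/formate hydrogenolysis of F2 (Pd2(dba)3·CHCl3, n‑Bu3P, HCO2NH4, THF, 25 °C) then delivers hydride to C8 anti to the departing epoxide oxygen, which puts C9 on the oxygen side and gives the same allene 19.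

2. Step 15 (Ag cycloisomerisation). The vinylallene could undergo competing carbocyclisation, or the axis could be scrambled and give C8 epimers. The fallback sets out from 19 and comes back at 20. Iodoetherification (NIS, CH2Cl2, 0 °C; anti addition of O and I across C7=C8) gives tert-butyl{[(2E)-3-[(2S,6S,7aR)-6-{[tert-butyl(dimethyl)silyl]oxy}-3-iodo-4,4,7a-trimethyl-2,4,5,6,7,7a-hexahydro-1-benzofuran-2-yl]but-2-en-1-yl]oxy}dimethylsilane F3. Pd‑catalysed reduction of the vinyl iodide (Pd(PPh3)4, Bu3SnH, THF) then gives 20.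

3. Step 6 (asymmetric hydroboration). The enantioselectivity of IpcBH2 on this cis‑disubstituted diene bond and its sense are the least secure stereochemical point before the new step. The fallback sets out from 7 and comes back at 12, replacing asymmetric induction by a diastereomer separation. Hydroboration with 9‑BBN (then NaOH/H2O2) gives racemic 4-{[(2-methoxypropan-2-yl)oxy]methyl}-3,5,5-trimethylcyclohex-3-en-1-ol F4. Silylation gives racemic tert-butyl[(4-{[(2-methoxypropan-2-yl)oxy]methyl}-3,5,5-trimethylcyclohex-3-en-1-yl)oxy]dimethylsilane F5, and PPTS/MeOH gives racemic (4-{[tert-butyl(dimethyl)silyl]oxy}-2,6,6-trimethylcyclohex-1-en-1-yl)methanol F6. The reagent‑controlled Sharpless epoxidation of step 9 converts the two enantiomers of F6 into 12 and its syn diastereomer [(1R,4R,6R)-4-{[tert-butyl(dimethyl)silyl]oxy}-2,2,6-trimethyl-7-oxabicyclo[4.1.0]heptan-1-yl]methanol F7, which is removed by chromatography (maximum 50 % of 12).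

**Further compounds**

F1 | step 14 | tert-butyl{[(2E)-3-iodobut-2-en-1-yl]oxy}dimethylsilane | C/C(I)=C\CO[Si](C)(C)C(C)(C)C
F2 | step 14 | tert-butyl{[(2E)-3-methyl-5-[(1R,4S,6R)-4-{[tert-butyl(dimethyl)silyl]oxy}-2,2,6-trimethyl-7-oxabicyclo[4.1.0]heptan-1-yl]pent-2-en-4-yn-1-yl]oxy}dimethylsilane | CC(C)(C)[Si](C)(C)OC/C=C(\C)C#C[C@]12C(C)(C)C[C@H](O[Si](C)(C)C(C)(C)C)C[C@@]1(C)O2
F3 | step 15 | tert-butyl{[(2E)-3-[(2S,6S,7aR)-6-{[tert-butyl(dimethyl)silyl]oxy}-3-iodo-4,4,7a-trimethyl-2,4,5,6,7,7a-hexahydro-1-benzofuran-2-yl]but-2-en-1-yl]oxy}dimethylsilane | CC(C)(C)[Si](C)(C)OC/C=C(\C)[C@H]1C(I)=C2C(C)(C)C[C@H](O[Si](C)(C)C(C)(C)C)C[C@@]2(C)O1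
F4 | step 6 | 4-{[(2-methoxypropan-2-yl)oxy]methyl}-3,5,5-trimethylcyclohex-3-en-1-ol (racemic) | COC(C)(C)OCC1=C(C)CC(O)CC1(C)C
F5 | step 6 | tert-butyl[(4-{[(2-methoxypropan-2-yl)oxy]methyl}-3,5,5-trimethylcyclohex-3-en-1-yl)oxy]dimethylsilane (racemic) | COC(C)(C)OCC1=C(C)CC(O[Si](C)(C)C(C)(C)C)CC1(C)C
F6 | step 6 | (4-{[tert-butyl(dimethyl)silyl]oxy}-2,6,6-trimethylcyclohex-1-en-1-yl)methanol (racemic) | OCC1=C(C)CC(O[Si](C)(C)C(C)(C)C)CC1(C)C
F7 | step 6 | [(1R,4R,6R)-4-{[tert-butyl(dimethyl)silyl]oxy}-2,2,6-trimethyl-7-oxabicyclo[4.1.0]heptan-1-yl]methanol | OC[C@]12C(C)(C)C[C@@H](O[Si](C)(C)C(C)(C)C)C[C@@]1(C)O2
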